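The synthesis rests on opening the dihydrofuran ring at C3–C3a and O1–C2 (ring atoms O1, C2, C3, C3a, C4–C7, C7a; side chain C1′–C10′). This exposes the enolised 1,3-dione C4(=O)–C3a=C7a–O1 of the six-membered ring as a two-point nucleophile: C3a is a soft carbon and O1 the enol oxygen. One palladium-catalysed operation joins both to a butenediyl bis(carbonate), closes the furan ring, sets C2 as (S) under ligand control and leaves a vinyl group on C2 as the handle for C1′. Its precursors are cyclohexane-1,3-dione and the dicarbonate of cis-butenediol. A homogeranyl chain from geranyl acetate, the C1′ methyl group and the C5 hydroxyl are added afterwards.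

Key step: step 2

Assumption: (R)-BINAP in step 2 and the (+)-oxaziridine in step 13 are taken to lead to (2S) and (5R); if a first run shows the opposite sense, the mirror-image ligand or reagent is used and nothing else changes.

Step 1
Reactants: 1 (Z)-but-2-ene-1,4-diol
Product: 2 (Z)-but-2-ene-1,4-diyl dimethyl dicarbonate
Conditions: ClCO2Me (2.4 equiv), pyridine, CH2Cl2, 0 °C → rt
Reagents that add atoms: methyl chloroformate, COC(=O)Cl
Why: Acylation of both primary allylic hydroxyl groups by the chloroformate with pyridine as HCl scavenger (carbonate formation) is routine and does not touch the Z-alkene.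

Step 2
Reactants: 3 cyclohexane-1,3-dione; 2 (Z)-but-2-ene-1,4-diyl dimethyl dicarbonate
Product: 5 (2S)-2-ethenyl-3,5,6,7-tetrahydro-1-benzofuran-4(2H)-one, via monoalkylated allyl carbonate 4 (not isolated)
Conditions: Pd2(dba)3·CHCl3 (2.5 mol %), (R)-BINAP (6 mol %), THF, rt
Reagents that add atoms: none
Why: Pd(0)/(R)-BINAP ionises one carbonate of 2 (CO2 and methoxide leave), the methoxide deprotonates 3, and the soft central carbon of the dione (the future C3a) attacks the unsubstituted allyl terminus to give 4 (C3–C3a); ionisation of the second carbonate then gives a tethered π-allyl complex that the enol oxygen traps at its near carbon (O1–C2). The closest known reaction type is the Pd-catalysed asymmetric allylic C-alkylation/O-cyclisation (formal [3+2] annulation) of 1,3-diketones with but-2-ene-1,4-diyl dicarbonates to 2-vinyl-2,3-dihydrofurans. The dihydrofuran ring closes in a 5-exo mode, the two remaining allyl carbons ending up as the exocyclic vinyl group. C2 is the only new stereocentre and is set by the chiral bisphosphine, because the diastereomeric π-allyl complexes interconvert by π–σ–π isomerisation faster than they cyclise, so both alkene geometries and both allyl faces should pass through the same favoured transition state. The step needs C- before O-alkylation, O-attack rather than a second C-attack, and 5-exo rather than 7-endo closure: the first follows from the softness of the dione carbon, the second from the reversibility under Pd(0) of the strained spiro-vinylcyclopropane that C-attack would give, and the third from the short tether, which lets the oxygen reach only the near allyl carbon.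

Step 3
Reactants: 5 (2S)-2-ethenyl-3,5,6,7-tetrahydro-1-benzofuran-4(2H)-one
Product: 7 (2S)-4-oxo-2,3,4,5,6,7-hexahydro-1-benzofuran-2-carbaldehyde, via vicinal diol 6 (not isolated)
Conditions: OsO4 (2 mol %), NaIO4, 2,6-lutidine, dioxane/H2O (3:1), rt; crude aldehyde dried and used at once
Reagents that add atoms: osmium tetroxide (catalytic oxygen carrier), O=[Os](=O)(=O)=O; sodium periodate (terminal oxidant), [Na+].[O-]I(=O)(=O)=O
Why: In this Lemieux–Johnson oxidation OsO4 should dihydroxylate only the monosubstituted vinyl group, the tetrasubstituted, acceptor-conjugated C3a=C7a bond being far less reactive, and periodate cleaves diol 6 in the same flask, while the lutidine buffer and immediate use of 7 keep C2, now next to an aldehyde, from epimerising.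

Step 4
Reactants: 8 geranyl acetate
Product: 9 (2E,6E)-8-hydroxy-3,7-dimethylocta-2,6-dien-1-yl acetate
Conditions: SeO2 (cat.), t-BuOOH, salicylic acid (cat.), CH2Cl2, rt
Reagents that add atoms: selenium dioxide (catalytic oxygen carrier), O=[Se]=O; tert-butyl hydroperoxide (terminal oxidant), CC(C)(C)OO
Why: The catalytic SeO2/t-BuOOH allylic oxidation (ene reaction followed by a [2,3]-sigmatropic shift) should attack the (E)-methyl group of the electron-rich terminal alkene, the 2,3-alkene being deactivated by the allylic acetate, and deliver the (E)-allylic alcohol.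

Step 5
Reactants: 9 (2E,6E)-8-hydroxy-3,7-dimethylocta-2,6-dien-1-yl acetate
Product: 10 (2E,6E)-8-(TBS-oxy)-3,7-dimethylocta-2,6-dien-1-yl acetate (TBS = tert-butyldimethylsilyl)
Conditions: TBSCl, imidazole, CH2Cl2, rt
Reagents that add atoms: tert-butyldimethylsilyl chloride, CC(C)(C)[Si](C)(C)Cl
Why: Silylation of the primary allylic alcohol with TBSCl/imidazole is standard and masks the future carboxyl carbon C10′ through the organometallic steps.

Step 6
Reactants: 10 (2E,6E)-8-(TBS-oxy)-3,7-dimethylocta-2,6-dien-1-yl acetate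
Product: 11 (2E,6E)-8-(TBS-oxy)-3,7-dimethylocta-2,6-dien-1-ol
Conditions: K2CO3 (cat.), MeOH, rt
Reagents that add atoms: none
Why: Base-catalysed transesterification with methanol removes the acetate, and the silyl ether is stable to these conditions.

Step 7
Reactants: 11 (2E,6E)-8-(TBS-oxy)-3,7-dimethylocta-2,6-dien-1-ol
Product: 12 [(2E,6E)-8-bromo-2,6-dimethylocta-2,6-dien-1-yl]oxy(tert-butyl)dimethylsilane
Conditions: CBr4, PPh3, CH2Cl2, 0 °C; used crude
Reagents that add atoms: carbon tetrabromide, BrC(Br)(Br)Br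
Why: The Appel reaction converts the primary allylic alcohol into the bromide by SN2 displacement of the oxyphosphonium group under neutral conditions, so neither allylic transposition nor loss of the silyl ether is expected.

Step 8
Reactants: 12 [(2E,6E)-8-bromo-2,6-dimethylocta-2,6-dien-1-yl]oxy(tert-butyl)dimethylsilane
Product: 13 tert-butyl{[(2E,6E)-2,6-dimethyl-9-(phenylsulfanyl)nona-2,6-dien-1-yl]oxy}dimethylsilane
Conditions: PhSMe, n-BuLi, DABCO, THF, 0 °C; CuI, −78 °C; then 12, −78 °C → rt
Reagents that add atoms: thioanisole (as its lithio, then copper derivative), CSc1ccccc1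
Why: This is a one-carbon homologation by SN2 alkylation of the (phenylsulfanyl)methyl copper reagent at the primary allylic bromide, the copper species suppressing SN2′ attack and metal–halogen exchange so that the E-alkene is retained.

Step 9
Reactants: 13 tert-butyl{[(2E,6E)-2,6-dimethyl-9-(phenylsulfanyl)nona-2,6-dien-1-yl]oxy}dimethylsilane
Product: 15 tert-butyl{[(2E,6E)-9-iodo-2,6-dimethylnona-2,6-dien-1-yl]oxy}dimethylsilane, via sulfonium iodide 14 (not isolated)
Conditions: MeI (excess), NaI, DMF, rt, dark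
Reagents that add atoms: methyl iodide, CI; sodium iodide (iodide pool), [Na+].[I-]
Why: S-Methylation gives sulfonium salt 14, in which iodide displaces thioanisole at the primary homoallylic carbon (SN2), a neutral sulfide-to-iodide exchange that the silyl ether and both alkenes should tolerate.

Step 10
Reactants: 15 tert-butyl{[(2E,6E)-9-iodo-2,6-dimethylnona-2,6-dien-1-yl]oxy}dimethylsilane; 7 (2S)-4-oxo-2,3,4,5,6,7-hexahydro-1-benzofuran-2-carbaldehyde
Product: 18 (2S)-2-[(4E,8E)-10-(TBS-oxy)-1-hydroxy-5,9-dimethyldeca-4,8-dien-1-yl]-3,5,6,7-tetrahydro-1-benzofuran-4(2H)-one (both C1′ epimers), via homoallyllithium 16 (not isolated), via homoallylmagnesium bromide 17 (not isolated)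
Conditions: t-BuLi (2.1 equiv), Et2O, −78 °C; MgBr2·OEt2; then 7, THF, −78 °C; H2O
Reagents that add atoms: none
Why: Iodine–lithium exchange and transmetallation give the homoallylic Grignard reagent, which at −78 °C should add only to the aldehyde (the vinylogous ester carbonyl C4 is far less electrophilic), and the new C1′ carbinol centre, formed without control, is erased by the next oxidation.

Step 11
Reactants: 18 (2S)-2-[(4E,8E)-10-(TBS-oxy)-1-hydroxy-5,9-dimethyldeca-4,8-dien-1-yl]-3,5,6,7-tetrahydro-1-benzofuran-4(2H)-one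
Product: 19 (2S)-2-[(4E,8E)-10-(TBS-oxy)-5,9-dimethyldeca-4,8-dienoyl]-3,5,6,7-tetrahydro-1-benzofuran-4(2H)-one
Conditions: Dess–Martin periodinane, CH2Cl2, 0 °C → rt
Reagents that add atoms: none
Why: Dess–Martin oxidation converts the secondary alcohol into the ketone under non-basic conditions, which matters because C2 is now α to a ketone and must not enolise.

Step 12
Reactants: 19 (2S)-2-[(4E,8E)-10-(TBS-oxy)-5,9-dimethyldeca-4,8-dienoyl]-3,5,6,7-tetrahydro-1-benzofuran-4(2H)-one
Product: 20 (2S)-2-[(2S,5E,9E)-11-(TBS-oxy)-2-hydroxy-6,10-dimethylundeca-5,9-dien-2-yl]-3,5,6,7-tetrahydro-1-benzofuran-4(2H)-one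
Conditions: MeTi(Oi-Pr)3 (1 M in THF, excess), CH2Cl2, −30 °C → rt; aqueous work-up
Reagents that add atoms: methyltitanium triisopropoxide, C[Ti](OC(C)C)(OC(C)C)OC(C)C
Why: The non-basic, non-chelating methyltitanium reagent should add only to the activated α-alkoxy ketone and do so through a Felkin–Anh (Cornforth-type) transition state, with the C2–O1 bond anti to the incoming methyl group and C2–H on the side of the chain, which sets C1′ as (S).

Step 13
Reactants: 20 (2S)-2-[(2S,5E,9E)-11-(TBS-oxy)-2-hydroxy-6,10-dimethylundeca-5,9-dien-2-yl]-3,5,6,7-tetrahydro-1-benzofuran-4(2H)-one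
Product: 22 (2S,5R)-2-[(2S,5E,9E)-11-(TBS-oxy)-2-hydroxy-6,10-dimethylundeca-5,9-dien-2-yl]-5-hydroxy-3,5,6,7-tetrahydro-1-benzofuran-4(2H)-one, via dilithium alkoxide enolate 21 (not isolated)
Conditions: LDA (2.2 equiv), THF, −78 °C; (+)-(camphorylsulfonyl)oxaziridine, −78 °C; AcOH, −78 °C
Reagents that add atoms: (+)-(2R,8aS)-(camphorylsulfonyl)oxaziridine, CC1(C)[C@@H]2CC[C@]13CS(=O)(=O)N4O[C@@]34C2
Why: After deprotonation of the tertiary hydroxyl, LDA removes the kinetically favoured α′ proton at C5 of the vinylogous ester and the cross-conjugated enolate 21 is hydroxylated by the camphor-derived N-sulfonyloxaziridine (asymmetric enolate hydroxylation with a Davis-type reagent), whose chirality rather than the remote C2 and C1′ centres should select the enolate face and set C5 as (R), the cold acid quench protecting the α-ketol from base.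

Step 14
Reactants: 22 (2S,5R)-2-[(2S,5E,9E)-11-(TBS-oxy)-2-hydroxy-6,10-dimethylundeca-5,9-dien-2-yl]-5-hydroxy-3,5,6,7-tetrahydro-1-benzofuran-4(2H)-one
Product: 23 (2S,5R)-2-[(2S,5E,9E)-2,11-dihydroxy-6,10-dimethylundeca-5,9-dien-2-yl]-5-hydroxy-3,5,6,7-tetrahydro-1-benzofuran-4(2H)-one
Conditions: TBAF, AcOH, THF, 0 °C → rt
Reagents that add atoms: none
Why: Fluoride-mediated desilylation, buffered with acetic acid so that the base-sensitive α-ketol at C5 is not epimerised, frees the primary allylic alcohol.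

Step 15
Reactants: 23 (2S,5R)-2-[(2S,5E,9E)-2,11-dihydroxy-6,10-dimethylundeca-5,9-dien-2-yl]-5-hydroxy-3,5,6,7-tetrahydro-1-benzofuran-4(2H)-one
Product: 24 (2E,6E,10S)-10-hydroxy-10-[(2S,5R)-5-hydroxy-4-oxo-2,3,4,5,6,7-hexahydro-1-benzofuran-2-yl]-2,6-dimethylundeca-2,6-dienal
Conditions: activated MnO2 (excess), CH2Cl2, rt
Reagents that add atoms: none
Why: Activated MnO2 oxidises allylic alcohols selectively, so the primary allylic alcohol should give the (E)-enal while the secondary α-ketol and the tertiary alcohol are left alone.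

Step 16
Reactants: 24 (2E,6E,10S)-10-hydroxy-10-[(2S,5R)-5-hydroxy-4-oxo-2,3,4,5,6,7-hexahydro-1-benzofuran-2-yl]-2,6-dimethylundeca-2,6-dienal
Product: 25 (2E,6E,10S)-10-hydroxy-10-[(2S,5R)-5-hydroxy-4-oxo-2,3,4,5,6,7-hexahydro-1-benzofuran-2-yl]-2,6-dimethylundeca-2,6-dienoic acid (target)
Conditions: NaClO2, NaH2PO4, 2-methylbut-2-ene, t-BuOH/H2O, 0 °C → rt
Reagents that add atoms: sodium chlorite, [Na+].[O-]Cl=O
Why: The Pinnick oxidation (chlorite with a hypochlorite scavenger at buffered pH) converts the enal into the acid without touching alcohols, alkenes or stereocentres.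

Compound list
1 | (Z)-but-2-ene-1,4-diol | OC/C=C\CO | starting material
2 | (Z)-but-2-ene-1,4-diyl dimethyl dicarbonate | COC(=O)OC/C=C\COC(=O)OC | intermediate
3 | cyclohexane-1,3-dione | O=C1CCCC(=O)C1 | starting material
4 | methyl (2E)-4-(2,6-dioxocyclohexyl)but-2-en-1-yl carbonate (E shown; any Z isomer converges) | O=C1CCCC(=O)C1C/C=C/COC(=O)OC | intermediate (not isolated)
5 | (2S)-2-ethenyl-3,5,6,7-tetrahydro-1-benzofuran-4(2H)-one | C=C[C@@H]1CC2=C(CCCC2=O)O1 | intermediate
6 | (2S)-2-(1,2-dihydroxyethyl)-3,5,6,7-tetrahydro-1-benzofuran-4(2H)-one (both carbinol epimers) | OCC(O)[C@@H]1CC2=C(CCCC2=O)O1 | intermediate (not isolated)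
7 | (2S)-4-oxo-2,3,4,5,6,7-hexahydro-1-benzofuran-2-carbaldehyde | O=C[C@@H]1CC2=C(CCCC2=O)O1 | intermediate
8 | geranyl acetate, (2E)-3,7-dimethylocta-2,6-dien-1-yl acetate | CC(C)=CCC/C(C)=C/COC(C)=O | starting material
9 | (2E,6E)-8-hydroxy-3,7-dimethylocta-2,6-dien-1-yl acetate | OC/C(C)=C/CC/C(C)=C/COC(C)=O | intermediate
10 | (2E,6E)-8-[(tert-butyldimethylsilyl)oxy]-3,7-dimethylocta-2,6-dien-1-yl acetate | CC(C)(C)[Si](C)(C)OC/C(C)=C/CC/C(C)=C/COC(C)=O | intermediate
11 | (2E,6E)-8-[(tert-butyldimethylsilyl)oxy]-3,7-dimethylocta-2,6-dien-1-ol | CC(C)(C)[Si](C)(C)OC/C(C)=C/CC/C(C)=C/CO | intermediate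
12 | [(2E,6E)-8-bromo-2,6-dimethylocta-2,6-dien-1-yl]oxy(tert-butyl)dimethylsilane | CC(C)(C)[Si](C)(C)OC/C(C)=C/CC/C(C)=C/CBr | intermediate
13 | tert-butyl{[(2E,6E)-2,6-dimethyl-9-(phenylsulfanyl)nona-2,6-dien-1-yl]oxy}dimethylsilane | CC(C)(C)[Si](C)(C)OC/C(C)=C/CC/C(C)=C/CCSc1ccccc1 | intermediate
14 | [(3E,7E)-9-[(tert-butyldimethylsilyl)oxy]-4,8-dimethylnona-3,7-dien-1-yl](methyl)phenylsulfonium iodide | CC(C)(C)[Si](C)(C)OC/C(C)=C/CC/C(C)=C/CC[S+](C)c1ccccc1.[I-] | intermediate (not isolated)
15 | tert-butyl{[(2E,6E)-9-iodo-2,6-dimethylnona-2,6-dien-1-yl]oxy}dimethylsilane | CC(C)(C)[Si](C)(C)OC/C(C)=C/CC/C(C)=C/CCI | intermediate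
16 | [(3E,7E)-9-[(tert-butyldimethylsilyl)oxy]-4,8-dimethylnona-3,7-dien-1-yl]lithium | CC(C)(C)[Si](C)(C)OC/C(C)=C/CC/C(C)=C/CC[Li] | intermediate (not isolated)
17 | [(3E,7E)-9-[(tert-butyldimethylsilyl)oxy]-4,8-dimethylnona-3,7-dien-1-yl]magnesium bromide | CC(C)(C)[Si](C)(C)OC/C(C)=C/CC/C(C)=C/CC[Mg]Br | intermediate (not isolated)
18 | (2S)-2-[(4E,8E)-10-[(tert-butyldimethylsilyl)oxy]-1-hydroxy-5,9-dimethyldeca-4,8-dien-1-yl]-3,5,6,7-tetrahydro-1-benzofuran-4(2H)-one (both C1′ epimers) | CC(C)(C)[Si](C)(C)OC/C(C)=C/CC/C(C)=C/CCC(O)[C@@H]1CC2=C(CCCC2=O)O1 | intermediate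
19 | (2S)-2-[(4E,8E)-10-[(tert-butyldimethylsilyl)oxy]-5,9-dimethyldeca-4,8-dienoyl]-3,5,6,7-tetrahydro-1-benzofuran-4(2H)-one | CC(C)(C)[Si](C)(C)OC/C(C)=C/CC/C(C)=C/CCC(=O)[C@@H]1CC2=C(CCCC2=O)O1 | intermediate
20 | (2S)-2-[(2S,5E,9E)-11-[(tert-butyldimethylsilyl)oxy]-2-hydroxy-6,10-dimethylundeca-5,9-dien-2-yl]-3,5,6,7-tetrahydro-1-benzofuran-4(2H)-one | CC(C)(C)[Si](C)(C)OC/C(C)=C/CC/C(C)=C/CC[C@](C)(O)[C@@H]1CC2=C(CCCC2=O)O1 | intermediate
21 | dilithium salt of 20 (C1′ alkoxide and C4=C5 enolate) | CC(C)(C)[Si](C)(C)OC/C(C)=C/CC/C(C)=C/CC[C@](C)(O[Li])[C@@H]1CC2=C(CCC=C2O[Li])O1 | intermediate (not isolated)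
22 | (2S,5R)-2-[(2S,5E,9E)-11-[(tert-butyldimethylsilyl)oxy]-2-hydroxy-6,10-dimethylundeca-5,9-dien-2-yl]-5-hydroxy-3,5,6,7-tetrahydro-1-benzofuran-4(2H)-one | CC(C)(C)[Si](C)(C)OC/C(C)=C/CC/C(C)=C/CC[C@](C)(O)[C@@H]1CC2=C(CC[C@@H](O)C2=O)O1 | intermediate
23 | (2S,5R)-2-[(2S,5E,9E)-2,11-dihydroxy-6,10-dimethylundeca-5,9-dien-2-yl]-5-hydroxy-3,5,6,7-tetrahydro-1-benzofuran-4(2H)-one | OC/C(C)=C/CC/C(C)=C/CC[C@](C)(O)[C@@H]1CC2=C(CC[C@@H](O)C2=O)O1 | intermediate
24 | (2E,6E,10S)-10-hydroxy-10-[(2S,5R)-5-hydroxy-4-oxo-2,3,4,5,6,7-hexahydro-1-benzofuran-2-yl]-2,6-dimethylundeca-2,6-dienal | O=C/C(C)=C/CC/C(C)=C/CC[C@](C)(O)[C@@H]1CC2=C(CC[C@@H](O)C2=O)O1 | intermediate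
25 | (2E,6E,10S)-10-hydroxy-10-[(2S,5R)-5-hydroxy-4-oxo-2,3,4,5,6,7-hexahydro-1-benzofuran-2-yl]-2,6-dimethylundeca-2,6-dienoic acid | C/C(=C\CC[C@](C)(O)[C@@H]1CC2=C(CC[C@@H](O)C2=O)O1)CC/C=C(\C)C(=O)O | target

Total step count: 16 (steps 1–3 to the core aldehyde 7, steps 4–9 to the chain iodide 15, steps 10–16 after the union).
Longest linear sequence: 13 steps, from geranyl acetate 8 to 25 (steps 4–16).

Steps most likely to fail

Step 2. The face discrimination in the oxygen ring closure may be insufficient. In addition, the product still carries an allylic C2–O1 bond to a good leaving group, so Pd(0) may re-ionise it and erode the enantiomeric purity with time. The fallback gives up asymmetric induction and moves stereocontrol to a resolution. It sets out from 3 and 2, which are joined with the achiral catalyst Pd(PPh3)4 in THF to racemic 2-ethenyl-3,5,6,7-tetrahydro-1-benzofuran-4(2H)-one F1. The enantiomers of F1 are separated by preparative chromatography on a chiral stationary phase, and the (S)-enantiomer is 5, where the route is rejoined.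

Step 13. Oxygen transfer to the enolate may show poor facial selectivity: the existing stereocentres are remote, and a cyclic enolate without an α-substituent offers the reagent little to grip. The fallback corrects C5 after the event instead of relying on reagent control. It sets out from 20, which is hydroxylated through 21 as before without any demand on selectivity. The unwanted (2S,5S)-epimer of 22, F2, is separated from 22 and inverted by Mitsunobu esterification (4-nitrobenzoic acid, PPh3, DIAD, THF) to the (5R) 4-nitrobenzoate of 22, F3. Mild methanolysis (K2CO3, MeOH, 0 °C) of F3 returns the material to the route at 22.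

Step 12. A chelated transition state may compete with the Felkin–Anh one, or the Felkin–Anh bias may be weak, so that C1′ forms with low selectivity; the addition to a ketone may also be slow. The fallback reverses the order in which the two carbon groups arrive, so that chelation control gives the (1′S) carbinol. It sets out from 7, which is treated with MeMgBr (THF, −78 °C) to give (2S)-2-(1-hydroxyethyl)-3,5,6,7-tetrahydro-1-benzofuran-4(2H)-one F4. Dess–Martin oxidation of F4 gives the methyl ketone (2S)-2-acetyl-3,5,6,7-tetrahydro-1-benzofuran-4(2H)-one F5. Grignard reagent 17 (from 15 as in step 10) is then added to F5 in CH2Cl2 with MgBr2·OEt2 at −78 °C, where attack on the O1/C=O chelate from the side of C2–H should give 20, the point of return.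

Further compounds
F1 | step 2 | racemic 2-ethenyl-3,5,6,7-tetrahydro-1-benzofuran-4(2H)-one | C=CC1CC2=C(CCCC2=O)O1
F2 | step 13 | (2S,5S)-2-[(2S,5E,9E)-11-[(tert-butyldimethylsilyl)oxy]-2-hydroxy-6,10-dimethylundeca-5,9-dien-2-yl]-5-hydroxy-3,5,6,7-tetrahydro-1-benzofuran-4(2H)-one | CC(C)(C)[Si](C)(C)OC/C(C)=C/CC/C(C)=C/CC[C@](C)(O)[C@@H]1CC2=C(CC[C@H](O)C2=O)O1
F3 | step 13 | (2S,5R)-2-[(2S,5E,9E)-11-[(tert-butyldimethylsilyl)oxy]-2-hydroxy-6,10-dimethylundeca-5,9-dien-2-yl]-4-oxo-2,3,4,5,6,7-hexahydro-1-benzofuran-5-yl 4-nitrobenzoate | CC(C)(C)[Si](C)(C)OC/C(C)=C/CC/C(C)=C/CC[C@](C)(O)[C@@H]1CC2=C(CC[C@@H](OC(=O)c3ccc(cc3)[N+](=O)[O-])C2=O)O1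
F4 | step 12 | (2S)-2-(1-hydroxyethyl)-3,5,6,7-tetrahydro-1-benzofuran-4(2H)-one (both carbinol epimers) | CC(O)[C@@H]1CC2=C(CCCC2=O)O1
F5 | step 12 | (2S)-2-acetyl-3,5,6,7-tetrahydro-1-benzofuran-4(2H)-one | CC(=O)[C@@H]1CC2=C(CCCC2=O)O1
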